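The 4,8-dihydroxy-6-methyl-1-tetralone half is cut at both aryl–carbon bonds of its carbocycle: arene carbons C8a and C4a become an aryne, and C1(=O)–C2–C3–C4(OH) comes from the bis-silyl enol ether of succinic anhydride. One aryne/2,5-bis(silyloxy)furan [4+2] cycloaddition on a bromocresol ether thus installs the whole 1,4-dioxygenated ring; hydrogenation, hydrolysis and asymmetric transfer hydrogenation then set C4. A second, SEM-protected aryne and furan give an oxabicycle whose rhodium-catalysed arylative ring opening creates the cis C3-aryl/C4-hydroxyl pair of the other half and joins the halves. A Markovnikov oxidation supplies the second ketone.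

Key step: step 3

Remark: the bridged compounds 7, 8, 9, 10 and 17 are racemic and are written without stereodescriptors, because the oxygen bridge fixes their relative configuration. The ligand antipode in step 9 is the one that gives the (1S,2R) cis series, to be calibrated on the unsubstituted parent oxabicycle.

Remark: the lower-half phenol is carried as a MOM acetal and the upper-half phenol as a SEM acetal. Both direct the lithiation that starts aryne formation and both are cleaved by acid in step 11. Fluoride remains a non-acidic option for the SEM ether, which sits next to the more ionisable benzylic carbinol.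

Step 1
Reactants: 1 3-bromo-5-methylphenol
Product: 2 1-bromo-3-(methoxymethoxy)-5-methylbenzene
Conditions: NaH, MOMCl, DMF, 0 °C to rt
Reagents that add atoms: chloromethyl methyl ether, COCCl
Why: Williamson-type O-alkylation of the sodium phenoxide gives the MOM ether, which later directs both ortho-lithiations of this half and survives strong base.

Step 2
Reactants: 3 succinic anhydride
Product: 4 2,5-bis(tert-butyldimethylsilyloxy)furan
Conditions: TBSOTf (2.2 equiv), Et3N (2.5 equiv), CH2Cl2, 0 °C to rt
Reagents that add atoms: tert-butyldimethylsilyl triflate, CC(C)(C)[Si](C)(C)OS(=O)(=O)C(F)(F)F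
Why: Double soft enolisation and O-silylation of the anhydride (silyl ketene acetal formation) gives the aromatic bis(silyloxy)furan, the usual way to such 2,5-dioxygenated furan dienes.

Step 3
Reactants: 2 1-bromo-3-(methoxymethoxy)-5-methylbenzene; 4 2,5-bis(tert-butyldimethylsilyloxy)furan
Product: 7 rac-1,4-bis(tert-butyldimethylsilyloxy)-5-(methoxymethoxy)-7-methyl-1,4-dihydro-1,4-epoxynaphthalene, via aryllithium 5 (not isolated), via aryne 6 (not isolated)
Conditions: LiN(i-Pr)2 (1.3 equiv) added to 2 and 4 (1.5 equiv), THF, −78 °C to −20 °C; pH 7 work-up, Et3N-deactivated silica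
Reagents that add atoms: none
Why: Amide deprotonation of 2 at the position acidified by both OMOM and Br gives aryllithium 5, which loses LiBr to aryne 6; its strained triple bond then adds in a concerted [4+2] cycloaddition across C2 and C5 of the electron-rich diene 4, making both aryl–carbon bonds (future C8a–C1 and C4a–C4 of the tetralone) at once. The closest known reaction type is the aryne–furan Diels–Alder reaction of 3-alkoxybenzynes with 2-alkoxy- and 2-silyloxyfurans. The six-membered carbocycle is closed in the [4+2] mode, suprafacial on both partners, and the furan oxygen becomes the bridge of a 7-oxabicyclo[2.2.1]heptadiene. The two bridgehead ketal carbons form as a racemic pair with bridge-fixed relative configuration and are erased in step 5, so no stereocontrol is needed. Because diene 4 is symmetrical, the unsymmetrical aryne raises no regiochemical question; the step needs only chemoselective trapping of 6 by 4 instead of by amine or by 5, which the high-lying HOMO of the diene, its excess, the low temperature and the bulky silyl groups should secure.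

Step 4
Reactants: 7 rac-1,4-bis(tert-butyldimethylsilyloxy)-5-(methoxymethoxy)-7-methyl-1,4-dihydro-1,4-epoxynaphthalene
Product: 8 rac-1,4-bis(tert-butyldimethylsilyloxy)-5-(methoxymethoxy)-7-methyl-1,2,3,4-tetrahydro-1,4-epoxynaphthalene
Conditions: H2 (1 atm), Pd/C, EtOAc with 1% Et3N, rt
Reagents that add atoms: none
Why: Catalytic hydrogenation of the strained bicyclic alkene from the exo face brings C2–C3 to the oxidation level of the tetralone while the ketals stay masked under buffered neutral conditions.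

Step 5
Reactants: 8 rac-1,4-bis(tert-butyldimethylsilyloxy)-5-(methoxymethoxy)-7-methyl-1,2,3,4-tetrahydro-1,4-epoxynaphthalene
Product: 11 [1-(methoxymethoxy)-3-methyl-5,8-dioxo-5,6,7,8-tetrahydronaphthalen-2-yl]boronic acid, via aryllithium 9 (not isolated), via dimethyl boronate 10 (not isolated)
Conditions: s-BuLi, TMEDA, THF, −78 °C; B(OMe)3, −78 to 0 °C; then 1 M aq. HCl, THF, 0 °C, short
Reagents that add atoms: trimethyl borate, COB(OC)OC; water, O
Why: OMOM-directed ortho-metalation at the only ortho C–H, electrophilic borylation and acid hydrolysis of the borate and of both silyl ketals should give the achiral 1,4-dione boronic acid, the bridgehead centers being lost.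

Step 6
Reactants: 11 [1-(methoxymethoxy)-3-methyl-5,8-dioxo-5,6,7,8-tetrahydronaphthalen-2-yl]boronic acid
Product: 12 [(5R)-5-hydroxy-1-(methoxymethoxy)-3-methyl-8-oxo-5,6,7,8-tetrahydronaphthalen-2-yl]boronic acid
Conditions: RuCl[(R,R)-TsDPEN](p-cymene) (1 mol%), HCO2H–Et3N (5:2), CH2Cl2, 0 °C to rt, stopped after one hydride equivalent
Reagents that add atoms: none
Why: Noyori asymmetric transfer hydrogenation should reduce the unhindered carbonyl peri to C–H in preference to the one shielded and deactivated by the peri OMOM group, and the (R,R) catalyst sets the (R) carbinol by the usual aryl/alkyl ketone model, as for 1-tetralone.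

Step 7
Reactants: 1 3-bromo-5-methylphenol
Product: 13 1-bromo-3-methyl-5-{[2-(trimethylsilyl)ethoxy]methoxy}benzene
Conditions: NaH, SEMCl, DMF, 0 °C to rt
Reagents that add atoms: 2-(trimethylsilyl)ethoxymethyl chloride, C[Si](C)(C)CCOCCl
Why: Williamson-type O-alkylation of the sodium phenoxide gives the SEM ether, an acetal that directs ortho-lithiation like MOM and is stable to amide base and aqueous carbonate.

Step 8
Reactants: 13 1-bromo-3-methyl-5-{[2-(trimethylsilyl)ethoxy]methoxy}benzene; 14 furan
Product: 17 rac-7-methyl-5-{[2-(trimethylsilyl)ethoxy]methoxy}-1,4-dihydro-1,4-epoxynaphthalene, via aryllithium 15 (not isolated), via aryne 16 (not isolated)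
Conditions: LiN(i-Pr)2, furan (10 equiv), THF, −78 °C to rt
Reagents that add atoms: none
Why: Lithiation between the acetal oxygen and Br, loss of LiBr and aryne–furan Diels–Alder reaction should give the oxabenzonorbornadiene as a racemate whose two bridgehead centers are fixed relative to each other by the bridge.

Step 9
Reactants: 12 [(5R)-5-hydroxy-1-(methoxymethoxy)-3-methyl-8-oxo-5,6,7,8-tetrahydronaphthalen-2-yl]boronic acid; 17 rac-7-methyl-5-{[2-(trimethylsilyl)ethoxy]methoxy}-1,4-dihydro-1,4-epoxynaphthalene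
Product: 18 (4R)-4-hydroxy-7-[(1S,2R)-1-hydroxy-6-methyl-8-{[2-(trimethylsilyl)ethoxy]methoxy}-1,2-dihydronaphthalen-2-yl]-8-(methoxymethoxy)-6-methyl-3,4-dihydronaphthalen-1(2H)-one
Conditions: [Rh(cod)Cl]2 (2.5 mol%), Josiphos ligand 1-[2-(diphenylphosphino)ferrocenyl]ethyl-di-tert-butylphosphine (6 mol%), Cs2CO3 (1 M aq.), 17 (2.2 equiv), THF, rt to 40 °C; neutral alumina chromatography
Reagents that add atoms: none
Why: Rhodium-catalysed asymmetric ring opening (transmetalation, syn-exo carborhodation, β-oxygen elimination) places aryl and hydroxyl cis, and the ligand chooses which alkene carbon is arylated, so the (1R,4S) enantiomer of 17 should give 18 while the other enantiomer gives a separable regioisomer (regiodivergent resolution, so that at most about half of 12 can reach 18).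

Step 10
Reactants: 18 (4R)-4-hydroxy-7-[(1S,2R)-1-hydroxy-6-methyl-8-{[2-(trimethylsilyl)ethoxy]methoxy}-1,2-dihydronaphthalen-2-yl]-8-(methoxymethoxy)-6-methyl-3,4-dihydronaphthalen-1(2H)-one
Product: 19 (3R,4S)-4-hydroxy-3-[(5R)-5-hydroxy-1-(methoxymethoxy)-3-methyl-8-oxo-5,6,7,8-tetrahydronaphthalen-2-yl]-7-methyl-5-{[2-(trimethylsilyl)ethoxy]methoxy}-3,4-dihydronaphthalen-1(2H)-one
Conditions: FeCl2 (10 mol%), neocuproine (10 mol%), PhSiH3, O2 (air), EtOH, rt
Reagents that add atoms: dioxygen, O=O
Why: Mukaiyama-type hydrogen-atom-transfer (Wacker-type) oxidation adds H to the non-benzylic alkene carbon, and O2 trapping of the benzylic radical gives the aryl ketone with Markovnikov regiochemistry under neutral conditions that leave the three stereocenters untouched.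

Step 11
Reactants: 19 (3R,4S)-4-hydroxy-3-[(5R)-5-hydroxy-1-(methoxymethoxy)-3-methyl-8-oxo-5,6,7,8-tetrahydronaphthalen-2-yl]-7-methyl-5-{[2-(trimethylsilyl)ethoxy]methoxy}-3,4-dihydronaphthalen-1(2H)-one
Product: 20 (3R,4S)-4,5-dihydroxy-3-[(5R)-1,5-dihydroxy-3-methyl-8-oxo-5,6,7,8-tetrahydronaphthalen-2-yl]-7-methyl-3,4-dihydronaphthalen-1(2H)-one
Conditions: 2 M aq. HCl, THF–i-PrOH, 0 °C to rt, monitored and stopped at full conversion
Reagents that add atoms: none
Why: Acid-catalysed acetal hydrolysis frees both phenols, the aryloxide being the better leaving group of the MOM and of the SEM acetal, under conditions kept mild to avoid ionisation of the benzylic carbinols.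

Compound list
1 | 3-bromo-5-methylphenol | Cc1cc(O)cc(Br)c1 | starting material
2 | 1-bromo-3-(methoxymethoxy)-5-methylbenzene | COCOc1cc(C)cc(Br)c1 | intermediate
3 | succinic anhydride | O=C1CCC(=O)O1 | starting material
4 | 2,5-bis(tert-butyldimethylsilyloxy)furan | CC(C)(C)[Si](C)(C)Oc1ccc(O[Si](C)(C)C(C)(C)C)o1 | intermediate
5 | [2-bromo-6-(methoxymethoxy)-4-methylphenyl]lithium | COCOc1cc(C)cc(Br)c1[Li] | intermediate
6 | 3-(methoxymethoxy)-5-methylbenzyne | COCOC1=CC(C)=CC#C1 | intermediate
7 | rac-1,4-bis(tert-butyldimethylsilyloxy)-5-(methoxymethoxy)-7-methyl-1,4-dihydro-1,4-epoxynaphthalene | COCOc1cc(C)cc2c1C1(O[Si](C)(C)C(C)(C)C)OC2(O[Si](C)(C)C(C)(C)C)C=C1 | intermediate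
8 | rac-1,4-bis(tert-butyldimethylsilyloxy)-5-(methoxymethoxy)-7-methyl-1,2,3,4-tetrahydro-1,4-epoxynaphthalene | COCOc1cc(C)cc2c1C1(O[Si](C)(C)C(C)(C)C)OC2(O[Si](C)(C)C(C)(C)C)CC1 | intermediate
9 | 6-lithio derivative of 8 | COCOc1c([Li])c(C)cc2c1C1(O[Si](C)(C)C(C)(C)C)OC2(O[Si](C)(C)C(C)(C)C)CC1 | intermediate
10 | dimethyl boronate of 8 at C6 | COCOc1c(B(OC)OC)c(C)cc2c1C1(O[Si](C)(C)C(C)(C)C)OC2(O[Si](C)(C)C(C)(C)C)CC1 | intermediate
11 | [1-(methoxymethoxy)-3-methyl-5,8-dioxo-5,6,7,8-tetrahydronaphthalen-2-yl]boronic acid | COCOc1c(B(O)O)c(C)cc2c1C(=O)CCC2=O | intermediate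
12 | [(5R)-5-hydroxy-1-(methoxymethoxy)-3-methyl-8-oxo-5,6,7,8-tetrahydronaphthalen-2-yl]boronic acid | COCOc1c(B(O)O)c(C)cc2c1C(=O)CC[C@H]2O | intermediate
13 | 1-bromo-3-methyl-5-{[2-(trimethylsilyl)ethoxy]methoxy}benzene | C[Si](C)(C)CCOCOc1cc(C)cc(Br)c1 | intermediate
14 | furan | c1ccoc1 | starting material
15 | [2-bromo-4-methyl-6-{[2-(trimethylsilyl)ethoxy]methoxy}phenyl]lithium | C[Si](C)(C)CCOCOc1cc(C)cc(Br)c1[Li] | intermediate
16 | 5-methyl-3-{[2-(trimethylsilyl)ethoxy]methoxy}benzyne | C[Si](C)(C)CCOCOC1=CC(C)=CC#C1 | intermediate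
17 | rac-7-methyl-5-{[2-(trimethylsilyl)ethoxy]methoxy}-1,4-dihydro-1,4-epoxynaphthalene | C[Si](C)(C)CCOCOc1cc(C)cc2c1C1OC2C=C1 | intermediate
18 | (4R)-4-hydroxy-7-[(1S,2R)-1-hydroxy-6-methyl-8-{[2-(trimethylsilyl)ethoxy]methoxy}-1,2-dihydronaphthalen-2-yl]-8-(methoxymethoxy)-6-methyl-3,4-dihydronaphthalen-1(2H)-one | Cc1cc(OCOCC[Si](C)(C)C)c2c(c1)C=C[C@H](c1c(C)cc3c(c1OCOC)C(=O)CC[C@H]3O)[C@@H]2O | intermediate
19 | (3R,4S)-4-hydroxy-3-[(5R)-5-hydroxy-1-(methoxymethoxy)-3-methyl-8-oxo-5,6,7,8-tetrahydronaphthalen-2-yl]-7-methyl-5-{[2-(trimethylsilyl)ethoxy]methoxy}-3,4-dihydronaphthalen-1(2H)-one | Cc1cc(OCOCC[Si](C)(C)C)c2c(c1)C(=O)C[C@H](c1c(C)cc3c(c1OCOC)C(=O)CC[C@H]3O)[C@@H]2O | intermediate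
20 | (3R,4S)-4,5-dihydroxy-3-[(5R)-1,5-dihydroxy-3-methyl-8-oxo-5,6,7,8-tetrahydronaphthalen-2-yl]-7-methyl-3,4-dihydronaphthalen-1(2H)-one | Cc1cc(O)c2c(c1)C(=O)C[C@H](c1c(C)cc3c(c1O)C(=O)CC[C@H]3O)[C@@H]2O | target

Total step count: 11. Longest linear sequence: 8 steps (steps 1, 3, 4, 5, 6, 9, 10, 11).

Steps most likely to fail

Step 9. Transmetalation of the doubly ortho-substituted boronic acid may be slow, so protodeboronation could outrun carborhodation, and ligand control over which alkene carbon is arylated may erode. The fallback sets out from 8 and comes back to the route at 18, using an aryl electrophile and a palladium cycle instead. Aryllithium 9, formed from 8 as in step 5, is quenched with I2 to give rac-1,4-bis(tert-butyldimethylsilyloxy)-6-iodo-5-(methoxymethoxy)-7-methyl-1,2,3,4-tetrahydro-1,4-epoxynaphthalene F1. The acid hydrolysis of step 5 then gives 6-iodo-5-(methoxymethoxy)-7-methyl-2,3-dihydronaphthalene-1,4-dione F2. The transfer hydrogenation of step 6 gives (4R)-4-hydroxy-7-iodo-8-(methoxymethoxy)-6-methyl-3,4-dihydronaphthalen-1(2H)-one F3. A reductive Heck-type ring opening of 17 with F3 (Pd(OAc)2, BINAP in the antipode that gives the (1S,2R) series, Zn powder, ZnCl2, Et3N, THF, 60 °C) should then lead to 18 by oxidative addition, syn-exo carbopalladation and β-oxygen elimination; hindered aryl–palladium species insert strained bicyclic alkenes readily.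

Step 10. The benzylic peroxy intermediate may be reduced to the alcohol instead of collapsing to the ketone, and the dihydronaphthalenol may dehydrate to a naphthalene. The fallback sets out from 18 and comes back to the route at 19 by ionic steps. Silylation (Et3SiOTf, 2,6-lutidine, CH2Cl2, −78 °C) gives the bis(triethylsilyl) ether of 18 F4. NBS in THF–H2O gives the bromohydrin with hydroxyl at the benzylic carbon F5. Dess–Martin periodinane gives the α-bromo ketone F6. Zn in AcOH removes bromine to give the bis(triethylsilyl) ether of 19 F7. Pyridine-buffered HF·pyridine then removes both triethylsilyl groups, leaving the SEM and MOM acetals, to give 19.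

Step 3. The lithium amide or aryllithium 5 may consume diene 4 by silyl transfer before the aryne forms, and the bis-ketal adduct may collapse hydrolytically to the quinone on isolation. The fallback sets out from 2 and comes back to the route at 11, with a base-stable mono-oxygenated diene and a later oxidation. Compound 2, commercial 2-methoxyfuran and LiN(i-Pr)2 give rac-1-methoxy-8-(methoxymethoxy)-6-methyl-1,4-dihydro-1,4-epoxynaphthalene F8, with the ketal carbon bonded to the ring carbon next to the OMOM-bearing carbon, as aryne polarisation predicts. Hydrogenation (H2, Pd/C, Et3N-buffered) gives rac-1-methoxy-8-(methoxymethoxy)-6-methyl-1,2,3,4-tetrahydro-1,4-epoxynaphthalene F9. Lithiation, borylation and acid hydrolysis as in step 5 give rac-[5-hydroxy-1-(methoxymethoxy)-3-methyl-8-oxo-5,6,7,8-tetrahydronaphthalen-2-yl]boronic acid F10. MnO2 oxidation of the benzylic alcohol then gives 11.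

Further compounds
F1 | step 9 | rac-1,4-bis(tert-butyldimethylsilyloxy)-6-iodo-5-(methoxymethoxy)-7-methyl-1,2,3,4-tetrahydro-1,4-epoxynaphthalene | COCOc1c(I)c(C)cc2c1C1(O[Si](C)(C)C(C)(C)C)OC2(O[Si](C)(C)C(C)(C)C)CC1
F2 | step 9 | 6-iodo-5-(methoxymethoxy)-7-methyl-2,3-dihydronaphthalene-1,4-dione | COCOc1c(I)c(C)cc2c1C(=O)CCC2=O
F3 | step 9 | (4R)-4-hydroxy-7-iodo-8-(methoxymethoxy)-6-methyl-3,4-dihydronaphthalen-1(2H)-one | COCOc1c(I)c(C)cc2c1C(=O)CC[C@H]2O
F4 | step 10 | bis(triethylsilyl) ether of 18 | Cc1cc(OCOCC[Si](C)(C)C)c2c(c1)C=C[C@H](c1c(C)cc3c(c1OCOC)C(=O)CC[C@H]3O[Si](CC)(CC)CC)[C@@H]2O[Si](CC)(CC)CC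
F5 | step 10 | bromohydrin of F4 (hydroxyl at the benzylic carbon, bromine at the neighbouring carbon of the former alkene) | Cc1cc(OCOCC[Si](C)(C)C)c2c(c1)C(O)C(Br)[C@H](c1c(C)cc3c(c1OCOC)C(=O)CC[C@H]3O[Si](CC)(CC)CC)[C@@H]2O[Si](CC)(CC)CC
F6 | step 10 | α-bromo ketone from F5 | Cc1cc(OCOCC[Si](C)(C)C)c2c(c1)C(=O)C(Br)[C@H](c1c(C)cc3c(c1OCOC)C(=O)CC[C@H]3O[Si](CC)(CC)CC)[C@@H]2O[Si](CC)(CC)CC
F7 | step 10 | bis(triethylsilyl) ether of 19 | Cc1cc(OCOCC[Si](C)(C)C)c2c(c1)C(=O)C[C@H](c1c(C)cc3c(c1OCOC)C(=O)CC[C@H]3O[Si](CC)(CC)CC)[C@@H]2O[Si](CC)(CC)CC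
F8 | step 3 | rac-1-methoxy-8-(methoxymethoxy)-6-methyl-1,4-dihydro-1,4-epoxynaphthalene | COCOc1cc(C)cc2c1C1(OC)OC2C=C1
F9 | step 3 | rac-1-methoxy-8-(methoxymethoxy)-6-methyl-1,2,3,4-tetrahydro-1,4-epoxynaphthalene | COCOc1cc(C)cc2c1C1(OC)OC2CC1
F10 | step 3 | rac-[5-hydroxy-1-(methoxymethoxy)-3-methyl-8-oxo-5,6,7,8-tetrahydronaphthalen-2-yl]boronic acid | COCOc1c(B(O)O)c(C)cc2c1C(=O)CCC2O
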